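**Retrosynthetic overview**

1. The target is the oleate of (3R)-β-cryptoxanthin, so the last disconnection is the ester C–O bond (O-acylation with oleoyl chloride).
2. The C7=C8 olefin is cut by a Wittig disconnection into a C10 ring phosphonium salt (the oxygenated end group) and commercial C30 β-apo-8'-carotenal, which brings the unsubstituted β ring and the rest of the polyene.
3. The oxygenated ring comes from an acyclic 1,5-diene phosphonium salt by a proton-initiated cation–olefin cyclisation (C1 cation, C1–C6 bond, loss of H-6), the chemistry of lycopene β-cyclase, run with the C3 oxygen already in place so that it delivers the Wittig salt directly.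
4. The acyclic precursor comes from (S)-epichlorohydrin (C2–C3–C4 and the only stereocentre), isopropenyl Grignard, acetylide and Me3Al/formaldehyde.
5. Ring order: only the oxygenated cyclohexene ring is built (step 5); the other ring is bought inside the C30 aldehyde.

Assumption: carotenoid numbering is used for the end group (C1 gem-dimethyl carbon, C3 carbinol, C5=C6 ring olefin, C7 exocyclic carbon), and trans-β-apo-8'-carotenal (the food colourant) is taken as a cheap commercial material.

**Route**

Step 1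
Reactants: 1 (S)-epichlorohydrin; 2 isopropenylmagnesium bromide
Product: 4 (2S)-2-(2-methylprop-2-en-1-yl)oxirane, via chlorohydrin 3 (not isolated)
Conditions: 2 (1.1 equiv), CuI (copper monoiodide, 5 mol %), THF, −40 → 0 °C; H2O quench; then NaOH (powder), Et2O, rt; distil
Reagents that add atoms: isopropenylmagnesium bromide, CC(=C)[Mg]Br
Why: Copper-catalysed Grignard opening of the epoxide at its unsubstituted CH2 (SN2) followed by Williamson ring closure of the chlorohydrin; the stereocentre is never a reaction site, so the S configuration of 1 is carried into 4.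

Step 2
Reactants: 4 (2S)-2-(2-methylprop-2-en-1-yl)oxirane; 5 lithium acetylide–ethylenediamine complex
Product: 6 (4S)-2-methylhept-1-en-6-yn-4-ol
Conditions: 5 (1.5 equiv), DMSO, 0 °C → rt, 12 h; H2O quench
Reagents that add atoms: lithium acetylide (ethylenediamine complex), [Li]C#C.NCCN
Why: SN2 opening of the terminal epoxide by acetylide at the CH2 carbon (epoxide alkynylation); the carbinol carbon is not touched and stays S.

Step 3
Reactants: 6 (4S)-2-methylhept-1-en-6-yn-4-ol; 7 trimethylaluminium; 8 paraformaldehyde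
Product: 10 (2E,5S)-3,7-dimethylocta-2,7-diene-1,5-diol, via alkenylalane 9 (not isolated)
Conditions: Me3Al (3 equiv), Cp2ZrCl2 (0.25 equiv), CH2Cl2, 0 °C → rt, 12 h; evaporate; THF, n-BuLi (1.1 equiv), −78 → 0 °C; (CH2O)n (excess), rt; aq. KNaC4H4O6 work-up
Reagents that add atoms: trimethylaluminium, C[Al](C)C; formaldehyde (from paraformaldehyde), C=O
Why: Negishi zirconium-catalysed carboalumination adds Me–Al syn across the terminal alkyne with methyl on the internal carbon, and the derived alkenylalanate is hydroxymethylated by formaldehyde with retention to give the E allylic alcohol (any Z isomer is equally usable in step 5); the stereocentre is untouched.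

Step 4
Reactants: 10 (2E,5S)-3,7-dimethylocta-2,7-diene-1,5-diol; 11 triphenylphosphine; 12 methanesulfonic acid; 13 acetic anhydride
Product: 15 [(2E,5S)-5-(acetyloxy)-3,7-dimethylocta-2,7-dien-1-yl]triphenylphosphonium methanesulfonate, via hydroxy phosphonium salt 14 (not isolated)
Conditions: PPh3 (1.05 equiv), MeSO3H (1.0 equiv), CH2Cl2, 35 °C, 24 h; then pyridine (3 equiv), Ac2O (1.5 equiv), DMAP (5 mol %), rt, 3 h; wash with dilute aq. MeSO3H; precipitate from EtOAc/Et2O
Reagents that add atoms: triphenylphosphine, c1ccc(cc1)P(c1ccccc1)c1ccccc1; methanesulfonic acid, CS(=O)(=O)O; acetic anhydride, CC(=O)OC(C)=O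
Why: Acid-mediated conversion of an allylic alcohol into its triphenylphosphonium salt (capture of the activated allyl system by PPh3, the standard preparation of carotenoid Wittig salts) occurs only at the primary allylic hydroxyl, and the remaining secondary alcohol is then acetylated (DMAP-catalysed acylation) without touching the stereocentre.

Step 5
Reactants: 15 [(2E,5S)-5-(acetyloxy)-3,7-dimethylocta-2,7-dien-1-yl]triphenylphosphonium methanesulfonate
Product: 16 {[(4R)-4-(acetyloxy)-2,6,6-trimethylcyclohex-1-en-1-yl]methyl}triphenylphosphonium methanesulfonate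
Conditions: MeSO3H–AcOH (1:3 v/v), 15–20 °C, 4–8 h (31P NMR control); ice-water; CH2Cl2 extraction; crystallise from EtOAc/Et2O
Reagents that add atoms: none
Why: Proposed new method: Markovnikov protonation of the 1,1-disubstituted alkene gives the tertiary C1 cation (the cation lycopene β-cyclase makes by protonating C2), C6 of the trisubstituted alkene attacks it to close the six-membered ring, and the tertiary C5 cation loses H-6 (acidified by the adjacent CH2PPh3+ group) so that the tetrasubstituted 5,6-olefin accumulates under reversible protonation; the phosphonium and acetate groups are acid-stable, the O-acetyl group suppresses retro-Prins fragmentation of the γ-oxy cation, and C3 is not a reacting centre, so its configuration is carried over unchanged (the descriptor becomes R only because ring closure changes the ranking of the two CH2 branches); the closest known reaction type is the H2SO4/AcOH cation–olefin cyclisation of geranyl aryl sulfones to β-cyclogeranyl sulfones and of pseudoionone to β-ionone.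

Step 6
Reactants: 16 {[(4R)-4-(acetyloxy)-2,6,6-trimethylcyclohex-1-en-1-yl]methyl}triphenylphosphonium methanesulfonate; 17 β-apo-8'-carotenal
Product: 20 (3R)-β-cryptoxanthin [(3R)-β,β-caroten-3-ol], via hydroxy ylide 18 (not isolated), via (7Z)-β-cryptoxanthin 19 (not isolated)
Conditions: 16 (1.1 equiv), NaOMe (2.5 equiv), MeOH/CH2Cl2, 0 °C → rt, 45 min; then 17 (1.0 equiv), rt, 16 h, Ar, dark; aqueous work-up; reflux in heptane, 6 h; crystallise from CH2Cl2/MeOH
Reagents that add atoms: β-apo-8'-carotenal, O=C/C(C)=C/C=C/C(C)=C/C=C/C=C(C)/C=C/C=C(C)/C=C/C1=C(C)CCCC1(C)C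
Why: Methoxide removes the acetate by transesterification and generates the allylic ylide, whose Wittig olefination with the polyenal forms C7=C8; the strained 7Z isomer converges thermally to the all-E polyene, and no stereocentre is touched.

Step 7
Reactants: 20 (3R)-β-cryptoxanthin; 21 oleoyl chloride
Product: 22 (3R)-β,β-caroten-3-yl (9Z)-octadec-9-enoate (β-cryptoxanthin oleate, CNP0152321.1)
Conditions: 21 (1.5 equiv), pyridine (3 equiv), DMAP (10 mol %), CH2Cl2, 0 °C → rt, Ar, dark; chromatography on deactivated silica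
Reagents that add atoms: oleoyl chloride, CCCCCCCC/C=C\CCCCCCCC(=O)Cl
Why: Nucleophilic acyl substitution at the hydroxyl oxygen (DMAP-catalysed esterification with an acid chloride) leaves the C3–O bond intact, so 3R is retained, and the cis olefin of the acyl chain is not touched.

**Compound list**

1 | (S)-epichlorohydrin, (2S)-2-(chloromethyl)oxirane | ClC[C@@H]1CO1 | starting material
2 | isopropenylmagnesium bromide | CC(=C)[Mg]Br | starting material
3 | (2S)-1-chloro-4-methylpent-4-en-2-ol | O[C@@H](CC(C)=C)CCl | intermediate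
4 | (2S)-2-(2-methylprop-2-en-1-yl)oxirane | CC(=C)C[C@H]1CO1 | intermediate
5 | lithium acetylide–ethylenediamine complex | [Li]C#C.NCCN | starting material
6 | (4S)-2-methylhept-1-en-6-yn-4-ol | O[C@@H](CC(C)=C)CC#C | intermediate
7 | trimethylaluminium | C[Al](C)C | starting material
8 | paraformaldehyde (source of formaldehyde) | C=O | starting material
9 | [(1E,4S)-4-(dimethylalumanyloxy)-2,6-dimethylhepta-1,6-dien-1-yl]dimethylalumane | C[Al](C)O[C@@H](CC(C)=C)C/C(C)=C/[Al](C)C | intermediate
10 | (2E,5S)-3,7-dimethylocta-2,7-diene-1,5-diol | O[C@@H](CC(C)=C)C/C(C)=C/CO | intermediate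
11 | triphenylphosphine | c1ccc(cc1)P(c1ccccc1)c1ccccc1 | starting material
12 | methanesulfonic acid | CS(=O)(=O)O | starting material
13 | acetic anhydride | CC(=O)OC(C)=O | starting material
14 | [(2E,5S)-5-hydroxy-3,7-dimethylocta-2,7-dien-1-yl]triphenylphosphonium methanesulfonate | O[C@@H](CC(C)=C)C/C(C)=C/C[P+](c1ccccc1)(c1ccccc1)c1ccccc1.CS(=O)(=O)[O-] | intermediate
15 | [(2E,5S)-5-(acetyloxy)-3,7-dimethylocta-2,7-dien-1-yl]triphenylphosphonium methanesulfonate | CC(=O)O[C@@H](CC(C)=C)C/C(C)=C/C[P+](c1ccccc1)(c1ccccc1)c1ccccc1.CS(=O)(=O)[O-] | intermediate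
16 | {[(4R)-4-(acetyloxy)-2,6,6-trimethylcyclohex-1-en-1-yl]methyl}triphenylphosphonium methanesulfonate | CC(=O)O[C@@H]1CC(C)=C(C[P+](c2ccccc2)(c2ccccc2)c2ccccc2)C(C)(C)C1.CS(=O)(=O)[O-] | intermediate
17 | β-apo-8'-carotenal (all-E 8'-apo-β-caroten-8'-al) | O=C/C(C)=C/C=C/C(C)=C/C=C/C=C(C)/C=C/C=C(C)/C=C/C1=C(C)CCCC1(C)C | starting material
18 | {[(4R)-4-hydroxy-2,6,6-trimethylcyclohex-1-en-1-yl]methylidene}triphenylphosphorane | O[C@@H]1CC(C)=C(C=P(c2ccccc2)(c2ccccc2)c2ccccc2)C(C)(C)C1 | intermediate
19 | (3R,7Z)-β-cryptoxanthin | O[C@@H]1CC(C)=C(\C=C/C(C)=C/C=C/C(C)=C/C=C/C=C(C)/C=C/C=C(C)/C=C/C2=C(C)CCCC2(C)C)C(C)(C)C1 | intermediate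
20 | (3R)-β-cryptoxanthin, all-E (3R)-β,β-caroten-3-ol | O[C@@H]1CC(C)=C(/C=C/C(C)=C/C=C/C(C)=C/C=C/C=C(C)/C=C/C=C(C)/C=C/C2=C(C)CCCC2(C)C)C(C)(C)C1 | intermediate
21 | oleoyl chloride, (9Z)-octadec-9-enoyl chloride | CCCCCCCC/C=C\CCCCCCCC(=O)Cl | starting material
22 | (3R)-β,β-caroten-3-yl (9Z)-octadec-9-enoate (β-cryptoxanthin oleate) | CCCCCCCC/C=C\CCCCCCCC(=O)O[C@@H]1CC(C)=C(/C=C/C(C)=C/C=C/C(C)=C/C=C/C=C(C)/C=C/C=C(C)/C=C/C2=C(C)CCCC2(C)C)C(C)(C)C1 | target

**Step count and risk**

Total step count: 7. Longest linear sequence: 7 steps (1 → 22).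

Most likely to fail, first: step 5. The cationic phosphonium group may slow the ring closure, and the acetate can hold the C1 cation as a cyclic acyloxonium ion. Double-bond isomers (4,5-ene or exocyclic) may also form, and the 4,5-ene would make the C3 acetate allylic and put the enantiomeric purity at risk. The fallback sets out from 10 and cyclises a neutral substrate before phosphorus is introduced. Acetylation of both hydroxyls (Ac2O, pyridine, DMAP) gives (2E,5S)-3,7-dimethylocta-2,7-diene-1,5-diyl diacetate F1. Low-temperature superacid cyclisation (ClSO3H, 2-nitropropane, −78 °C) gives [(4R)-4-(acetyloxy)-2,6,6-trimethylcyclohex-1-en-1-yl]methyl acetate F2. Treatment with PPh3 and MeSO3H (CH2Cl2, 40 °C) then converts only the allylic primary acetate of the 5,6-ene isomer into the phosphonium salt, so the other olefin isomers are washed away, and the route is rejoined at 16.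

Second: step 6. The ylide sits on a carbon flanked by a tetrasubstituted ring olefin and the aldehyde is an α-methyl enal, so conversion may be low. The fallback sets out from 10 and makes the C7=C8 bond by a Julia–Kocienski olefination. Mitsunobu thioetherification of the primary allylic hydroxyl (1-phenyl-1H-tetrazole-5-thiol, PPh3, DIAD, THF, 0 °C) gives (4S,6E)-2,6-dimethyl-8-[(1-phenyl-1H-tetrazol-5-yl)sulfanyl]octa-1,6-dien-4-ol F3. Acetylation (Ac2O, pyridine) gives (4S,6E)-2,6-dimethyl-8-[(1-phenyl-1H-tetrazol-5-yl)sulfanyl]octa-1,6-dien-4-yl acetate F4. Oxidation ((NH4)6Mo7O24, H2O2, EtOH) gives (4S,6E)-2,6-dimethyl-8-[(1-phenyl-1H-tetrazol-5-yl)sulfonyl]octa-1,6-dien-4-yl acetate F5. Cyclisation of this neutral allylic sulfone (MeSO3H/AcOH, the substrate class with direct precedent) gives (1R)-3,5,5-trimethyl-4-{[(1-phenyl-1H-tetrazol-5-yl)sulfonyl]methyl}cyclohex-3-en-1-yl acetate F6. Olefination with 17 (KN(SiMe3)2, THF, −78 °C → rt, then reflux in heptane) gives (3R)-β-cryptoxanthin acetate F7, and methanolysis (K2CO3, MeOH/CH2Cl2) rejoins the route at 20.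

Third: step 3. The free hydroxyl consumes Me3Al and the hydroxymethylation of the alkenylalanate can be low-yielding. The fallback sets out from 6 and builds the trisubstituted olefin by the iodo-alkenol route. Double deprotonation (n-BuLi, 2.2 equiv, THF, −78 °C) and paraformaldehyde give (5S)-7-methyloct-7-en-2-yne-1,5-diol F8. Hydroxyl-directed trans-hydroalumination (NaAlH2(OCH2CH2OMe)2, THF, 0 °C) and iodination (I2, −78 °C) give (2Z,5S)-3-iodo-7-methylocta-2,7-diene-1,5-diol F9. Methylation with retention of olefin geometry (Me2CuLi, excess, Et2O, 0 °C) rejoins the route at 10.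

**Further compounds**

F1 | step 5 | (2E,5S)-3,7-dimethylocta-2,7-diene-1,5-diyl diacetate | CC(=O)O[C@@H](CC(C)=C)C/C(C)=C/COC(C)=O
F2 | step 5 | [(4R)-4-(acetyloxy)-2,6,6-trimethylcyclohex-1-en-1-yl]methyl acetate | CC(=O)O[C@@H]1CC(C)=C(COC(C)=O)C(C)(C)C1
F3 | step 6 | (4S,6E)-2,6-dimethyl-8-[(1-phenyl-1H-tetrazol-5-yl)sulfanyl]octa-1,6-dien-4-ol | O[C@@H](CC(C)=C)C/C(C)=C/CSc1nnnn1-c1ccccc1
F4 | step 6 | (4S,6E)-2,6-dimethyl-8-[(1-phenyl-1H-tetrazol-5-yl)sulfanyl]octa-1,6-dien-4-yl acetate | CC(=O)O[C@@H](CC(C)=C)C/C(C)=C/CSc1nnnn1-c1ccccc1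
F5 | step 6 | (4S,6E)-2,6-dimethyl-8-[(1-phenyl-1H-tetrazol-5-yl)sulfonyl]octa-1,6-dien-4-yl acetate | CC(=O)O[C@@H](CC(C)=C)C/C(C)=C/CS(=O)(=O)c1nnnn1-c1ccccc1
F6 | step 6 | (1R)-3,5,5-trimethyl-4-{[(1-phenyl-1H-tetrazol-5-yl)sulfonyl]methyl}cyclohex-3-en-1-yl acetate | CC(=O)O[C@@H]1CC(C)=C(CS(=O)(=O)c2nnnn2-c2ccccc2)C(C)(C)C1
F7 | step 6 | (3R)-β-cryptoxanthin acetate, (3R)-β,β-caroten-3-yl acetate | CC(=O)O[C@@H]1CC(C)=C(/C=C/C(C)=C/C=C/C(C)=C/C=C/C=C(C)/C=C/C=C(C)/C=C/C2=C(C)CCCC2(C)C)C(C)(C)C1
F8 | step 3 | (5S)-7-methyloct-7-en-2-yne-1,5-diol | O[C@@H](CC(C)=C)CC#CCO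
F9 | step 3 | (2Z,5S)-3-iodo-7-methylocta-2,7-diene-1,5-diol | O[C@@H](CC(C)=C)C/C(I)=C/CO
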